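## Retrosynthetic overview

- The target is the 3-methylbut-2-enoate of a 2-substituted 8-hydroxy-5-methoxy-1,4-naphthoquinone. Taken back first are the ester (Steglich), the quinone (Teuber oxidation of a 1-naphthol) and the naphthol (acid opening of an oxygen-bridged dihydronaphthalene).
- Key disconnection: C1–C8a and C4–C4a, an intramolecular aryne–furan [4+2] that builds ring B onto the bought ring A. The feature used is that O8 (on C8) and O1' (on C1') lie on the same edge, C8–C8a–C1–C2–C1', so one iPr2Si atom can join the phenol to the 3-furyl carbinol and leave only one furan orientation within reach.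
- Ring order: ring A is bought. Step 6 closes the oxygen-bridged six-membered ring B and, through the same C1–C8a bond, the eight-membered ring C8–O–Si–O–C1'–C2–C1–C8a.
- Repair of the endgame: the tether is cut while C1 is still sp3, because O–Si–O cannot span a flat C8–C8a–C1–C2 unit across the C1 substituent. Two TBS groups then mask O8 and O1' up to the quinone.
- The precursor comes from three pieces: (S)-carbinol 6 (Keck allylation, cross-metathesis), phenol 11 (ortho-lithiation/bromination, mono-demethylation) and iPr2SiCl2.

Key step: step 6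

Remark on numbering: atom numbers follow the target throughout (C1 and C4 are the quinone carbonyl carbons, C2 carries the side chain, C1' is its carbinol carbon, C5 bears OMe, C8 bears OH).

Assumption: facial selectivity in step 6 is not needed. Compounds 17–19 are drawn as one bridgehead diastereomer; its C1/C4 epimer, if formed, is carried through the same steps and converges at naphthol 20.

## Route

Step 1
Reactants: 1 3-furaldehyde; 2 allyltributylstannane
Product: 4 (S)-1-(furan-3-yl)but-3-en-1-ol, via tributylstannyl ether 3 (not isolated)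
Conditions: (S)-BINOL (20 mol %), Ti(OiPr)4 (10 mol %), 4 Å MS, CH2Cl2, −20 °C; aq. NaHCO3
Reagents that add atoms: allyltributylstannane (2), C=CC[Sn](CCCC)(CCCC)CCCC
Why: Keck asymmetric allylation, in which the (S)-BINOL–titanium Lewis acid blocks one face of the aldehyde so that allyl transfer from tin sets C1' as (S), the sense this ligand gives with aryl aldehydes (furyl outranks allyl).

Step 2
Reactants: 4 (S)-1-(furan-3-yl)but-3-en-1-ol; 5 2-methylbut-2-ene
Product: 6 (S)-1-(furan-3-yl)-4-methylpent-3-en-1-ol
Conditions: second-generation Grubbs catalyst (H2IMes)(PCy3)Cl2Ru=CHPh (3 mol %), 2-methylbut-2-ene (excess)/CH2Cl2, 40 °C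
Reagents that add atoms: 2-methylbut-2-ene (5), CC=C(C)C
Why: Olefin cross-metathesis of a terminal alkene with excess trisubstituted alkene exchanges =CH2 for =CMe2 with loss of propene; the free alcohol and furan are tolerated and C1' is not touched.

Step 3
Reactants: 7 2-bromo-1,4-dimethoxybenzene
Product: 9 2,3-dibromo-1,4-dimethoxybenzene, via aryllithium 8 (not isolated)
Conditions: LiN(iPr)2 (1.1 equiv), THF, −78 °C; then BrCCl2CCl2Br, −78 °C to rt
Reagents that add atoms: 1,2-dibromo-1,1,2,2-tetrachloroethane, BrC(Cl)(Cl)C(Cl)(Cl)Br
Why: Directed ortho-metalation by an amide base (no bromine–lithium exchange) removes the most acidic proton, the one flanked by Br and OMe, and the aryllithium takes bromine from the positive-bromine donor.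

Step 4
Reactants: 9 2,3-dibromo-1,4-dimethoxybenzene
Product: 11 2,3-dibromo-4-methoxyphenol, via aryloxydibromoborane 10 (not isolated)
Conditions: BBr3 (1.0 equiv), CH2Cl2, −78 to 0 °C; H2O
Reagents that add atoms: none
Why: Lewis-acid cleavage of an aryl methyl ether on a symmetric substrate, so either methoxy group gives the same phenol; limiting BBr3 and the lower basicity of the remaining methoxy oxygen after the first cleavage should favour mono-cleavage, and the phenol is separated from unreacted 9 by base extraction.

Step 5
Reactants: 6 (S)-1-(furan-3-yl)-4-methylpent-3-en-1-ol; 12 dichlorodiisopropylsilane; 11 2,3-dibromo-4-methoxyphenol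
Product: 14 (2,3-dibromo-4-methoxyphenoxy)[(1S)-1-(furan-3-yl)-4-methylpent-3-enyloxy]diisopropylsilane, via chlorosilane 13 (not isolated)
Conditions: 12 (1.05 equiv), Et3N, DMAP (cat.), CH2Cl2, 0 °C, slow addition of 6; then 11, Et3N, rt
Reagents that add atoms: dichlorodiisopropylsilane (12), CC(C)[Si](Cl)(Cl)C(C)C
Why: Two successive nucleophilic substitutions at silicon, in which the bulky isopropyl groups make the second Si–Cl much slower than the first, so the slowly added carbinol stops at the monochloride and the phenol then fills the remaining site.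

Step 6
Reactants: 14 (2,3-dibromo-4-methoxyphenoxy)[(1S)-1-(furan-3-yl)-4-methylpent-3-enyloxy]diisopropylsilane
Product: 17 silicon-tethered 5-methoxy-1,4-epoxy-1,4-dihydronaphthalene (1S,4R,1'S as drawn), via aryllithium 15 (not isolated), via aryne 16 (not isolated)
Conditions: n-BuLi (1.05 equiv), THF (0.005 M), −78 °C, then slowly to −20 °C
Reagents that add atoms: none
Why: Bromine–lithium exchange should occur at the bromine next to the methoxy group (the better lithium-binding neighbour) to give 15, which loses LiBr to aryne 16; the tethered furan then adds across its C2 and C5 in a concerted suprafacial [4+2], forming C1–C8a and C4–C4a. The closest known reaction type is the silicon-tethered intramolecular aryne–furan Diels–Alder reaction of ortho-dihaloaryl silyl ethers. The six-membered ring B with its oxygen bridge closes by the cycloaddition itself, and the eight-membered ring C8–O–Si–O–C1'–C2–C1–C8a closes through the new C1–C8a bond, the tether supplying the rest; the sp3 bridgehead C1 kinks the C8–C8a–C1–C2 unit enough for the short link to reach. The new bridgehead stereocentres C1 and C4 are cis by the suprafacial mode, and their sense relative to C1' follows from the furan face the tether presents (the homoprenyl group on C1' is expected to point away from the medium ring); either sense serves, since both become sp2 in step 9. The step needs regioselectivity, secured because in the opposite orientation a model places C1' about 6 Å from O8, beyond the reach of O–Si–O; it also needs exchange to outrun attack of n-BuLi on silicon or on the strained alkene of 17 and migration of silicon to an ortho-lithiated carbon, which stoichiometric base at −78 °C and the bulky isopropyl groups should secure, while high dilution suppresses intermolecular capture.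

Step 7
Reactants: 17 silicon-tethered cycloadduct
Product: 18 (1S,4R)-2-[(1S)-1-hydroxy-4-methylpent-3-enyl]-5-methoxy-1,4-dihydro-1,4-epoxynaphthalen-8-ol
Conditions: Bu4NF (2.5 equiv), AcOH (2.5 equiv), THF, 0 °C to rt
Reagents that add atoms: none
Why: Fluoride-mediated desilylation (aryloxide, then alkoxide, leaves silicon) under acetic acid buffering spares the acid-sensitive oxygen bridge, and it is done now because the eight-membered ring could not survive the flattening of C1 and C2 in the later naphthol and quinone.

Step 8
Reactants: 18 diol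
Product: 19 bis(tert-butyldimethylsilyl) ether of 18 (at O8 and O1')
Conditions: TBSCl (3 equiv), imidazole (6 equiv), DMF, rt
Reagents that add atoms: tert-butyldimethylsilyl chloride, CC(C)(C)[Si](C)(C)Cl
Why: Standard imidazole-promoted silylation of a phenol and a secondary alcohol; O8 must be masked so that the later oxidation finds a free phenol only in ring B, and O1' so that the carbinol is a poor leaving group under acid.

Step 9
Reactants: 19 bis-TBS ether
Product: 20 8-(tert-butyldimethylsilyloxy)-2-[(1S)-1-(tert-butyldimethylsilyloxy)-4-methylpent-3-enyl]-5-methoxynaphthalen-1-ol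
Conditions: CF3CO2H (0.1 equiv), CH2Cl2, −20 to 0 °C; NaHCO3 quench
Reagents that add atoms: none
Why: Acid-catalysed isomerisation of a 1,4-epoxy-1,4-dihydronaphthalene to a 1-naphthol, by protonation of the bridge oxygen, C4–O ionisation to a cation stabilised by the C5 methoxy group and the substituted C2 terminus, 1,2-hydride shift from C1 to C2 and proton loss; both bridgehead stereocentres disappear, C1' is not part of the cation, and the regioisomeric 4-naphthol would lead to the same quinone.

Step 10
Reactants: 20 naphthol
Product: 21 8-(tert-butyldimethylsilyloxy)-2-[(1S)-1-(tert-butyldimethylsilyloxy)-4-methylpent-3-enyl]-5-methoxy-1,4-naphthoquinone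
Conditions: (KSO3)2NO (3 equiv), KH2PO4, acetone/H2O, 0 °C to rt
Reagents that add atoms: potassium nitrosodisulfonate (KSO3)2NO, [K+].[K+].[O-]S(=O)(=O)N([O])S(=O)(=O)[O-]
Why: Teuber oxidation, in which the nitroxyl radical attacks only the free phenol and delivers oxygen to its open para position C4, so that ring B becomes the 1,4-quinone while ring A, carrying only ether oxygens, is left alone.

Step 11
Reactants: 21 bis-TBS quinone
Product: 22 8-hydroxy-2-[(1S)-1-hydroxy-4-methylpent-3-enyl]-5-methoxy-1,4-naphthoquinone
Conditions: HF·pyridine, pyridine, THF, 0 °C to rt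
Reagents that add atoms: none
Why: Fluoride desilylation in a weakly acidic medium removes the aryl and the secondary alkyl TBS ethers without exposing the base-sensitive quinone to alkoxide, and the carbinol next to the electron-poor quinone no longer ionises.

Step 12
Reactants: 22 quinone diol; 23 3-methylbut-2-enoic acid
Product: 24 (1S)-1-(8-hydroxy-5-methoxy-1,4-dioxo-1,4-dihydronaphthalen-2-yl)-4-methylpent-3-enyl 3-methylbut-2-enoate (CNP0299347.1)
Conditions: 23 (1.5 equiv), N,N'-dicyclohexylcarbodiimide (1.5 equiv), DMAP (0.2 equiv), CH2Cl2, 0 °C to rt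
Reagents that add atoms: 3-methylbut-2-enoic acid (23), CC(C)=CC(=O)O
Why: Steglich esterification acylates the side-chain alcohol selectively because the C8 phenol is held in a hydrogen bond to the C1 carbonyl, and acyl transfer at oxygen leaves the configuration at C1' unchanged; low temperature and catalytic DMAP limit deconjugation of the acyl group.

## Compound list

1 | 3-furaldehyde | O=Cc1ccoc1 | starting material
2 | allyltributylstannane | C=CC[Sn](CCCC)(CCCC)CCCC | starting material
3 | tributylstannyl ether of (S)-1-(furan-3-yl)but-3-en-1-ol | CCCC[Sn](CCCC)(CCCC)O[C@@H](CC=C)c1ccoc1 | intermediate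
4 | (S)-1-(furan-3-yl)but-3-en-1-ol | O[C@@H](CC=C)c1ccoc1 | intermediate
5 | 2-methylbut-2-ene | CC=C(C)C | starting material
6 | (S)-1-(furan-3-yl)-4-methylpent-3-en-1-ol | O[C@@H](CC=C(C)C)c1ccoc1 | intermediate
7 | 2-bromo-1,4-dimethoxybenzene | COc1ccc(OC)c(Br)c1 | starting material
8 | 2-bromo-3,6-dimethoxyphenyllithium | COc1ccc(OC)c(Br)c1[Li] | intermediate
9 | 2,3-dibromo-1,4-dimethoxybenzene | COc1ccc(OC)c(Br)c1Br | intermediate
10 | dibromo(2,3-dibromo-4-methoxyphenoxy)borane | COc1ccc(OB(Br)Br)c(Br)c1Br | intermediate
11 | 2,3-dibromo-4-methoxyphenol | COc1ccc(O)c(Br)c1Br | intermediate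
12 | dichlorodiisopropylsilane | CC(C)[Si](Cl)(Cl)C(C)C | starting material
13 | chloro[(1S)-1-(furan-3-yl)-4-methylpent-3-enyloxy]diisopropylsilane | CC(C)[Si](Cl)(C(C)C)O[C@@H](CC=C(C)C)c1ccoc1 | intermediate
14 | (2,3-dibromo-4-methoxyphenoxy)[(1S)-1-(furan-3-yl)-4-methylpent-3-enyloxy]diisopropylsilane | COc1ccc(O[Si](C(C)C)(C(C)C)O[C@@H](CC=C(C)C)c2ccoc2)c(Br)c1Br | intermediate
15 | aryllithium from 14 (Li in place of the Br next to OMe) | COc1ccc(O[Si](C(C)C)(C(C)C)O[C@@H](CC=C(C)C)c2ccoc2)c(Br)c1[Li] | intermediate
16 | aryne from 15 (triple bond between the two former C–Br carbons) | COC1=CC=C(O[Si](C(C)C)(C(C)C)O[C@@H](CC=C(C)C)c2ccoc2)C#C1 | intermediate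
17 | tethered cycloadduct: (1S,4R)-5-methoxy-1,4-epoxy-1,4-dihydronaphthalene with O8 and the (1'S)-C1' oxygen of the 4-methylpent-3-enyl chain on C2 joined by Si(iPr)2 (eight-membered ring) | COc1ccc2O[Si](C(C)C)(C(C)C)O[C@@H](CC=C(C)C)C3=C[C@H]4O[C@@H]3c2c14 | intermediate
18 | (1S,4R)-2-[(1S)-1-hydroxy-4-methylpent-3-enyl]-5-methoxy-1,4-dihydro-1,4-epoxynaphthalen-8-ol | COc1ccc(O)c2c1[C@H]1C=C([C@@H](O)CC=C(C)C)[C@@H]2O1 | intermediate
19 | bis(tert-butyldimethylsilyl) ether of 18 | COc1ccc(O[Si](C)(C)C(C)(C)C)c2c1[C@H]1C=C([C@@H](O[Si](C)(C)C(C)(C)C)CC=C(C)C)[C@@H]2O1 | intermediate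
20 | 8-(tert-butyldimethylsilyloxy)-2-[(1S)-1-(tert-butyldimethylsilyloxy)-4-methylpent-3-enyl]-5-methoxynaphthalen-1-ol | COc1ccc(O[Si](C)(C)C(C)(C)C)c2c(O)c([C@@H](O[Si](C)(C)C(C)(C)C)CC=C(C)C)ccc12 | intermediate
21 | 8-(tert-butyldimethylsilyloxy)-2-[(1S)-1-(tert-butyldimethylsilyloxy)-4-methylpent-3-enyl]-5-methoxy-1,4-naphthoquinone | COc1ccc(O[Si](C)(C)C(C)(C)C)c2c1C(=O)C=C([C@@H](O[Si](C)(C)C(C)(C)C)CC=C(C)C)C2=O | intermediate
22 | 8-hydroxy-2-[(1S)-1-hydroxy-4-methylpent-3-enyl]-5-methoxy-1,4-naphthoquinone | COc1ccc(O)c2c1C(=O)C=C([C@@H](O)CC=C(C)C)C2=O | intermediate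
23 | 3-methylbut-2-enoic acid | CC(C)=CC(=O)O | starting material
24 | (1S)-1-(8-hydroxy-5-methoxy-1,4-dioxo-1,4-dihydronaphthalen-2-yl)-4-methylpent-3-enyl 3-methylbut-2-enoate (CNP0299347.1) | COc1ccc(O)c2c1C(=O)C=C([C@H](CC=C(C)C)OC(=O)C=C(C)C)C2=O | target

## Step count and risks

Total steps: 12. Longest linear sequence: 10 (steps 1, 2, 5, 6, 7, 8, 9, 10, 11, 12).

**Risk 1, step 6.** The short O–Si–O link may hold the furan too far from the aryne in the transition state. The aryne would then be consumed by intermolecular addition (oligomers, butyl adducts), or silicon would migrate to the lithiated carbon. The fallback lengthens the tether by one siloxane unit. It sets out from 6 and 11, which are joined with 1,3-dichloro-1,1,3,3-tetraisopropyldisiloxane (Et3N, DMAP, CH2Cl2) to the disiloxane-linked bis-ether F1. n-BuLi at −78 °C under the same dilution should give the ten-membered-ring cycloadduct F2; the wrong furan orientation would still require a fully extended chain. Bu4NF/AcOH then removes the tether and the route is rejoined at 18.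

**Risk 2, step 9.** Under acid the electron-rich ortho-hydroxybenzylic silyl ether may ionise at C1', which erodes the configuration. The acid may also remove silyl groups or add to the prenyl alkene. The fallback opens the bridge without acid and sets out from 19. Ni(cod)2 with Ph2P(CH2)4PPh2 (catalytic) and iBu2AlH in THF should effect reductive ring opening: hydride goes to C2 from the bridge face, then the C4–O bond is lost by β-elimination. This gives the trans-1,2-dihydronaphthalen-1-ol F3. Dess–Martin periodinane with NaHCO3 oxidises the benzylic alcohol to the 2H-naphthalen-1-one F4, which enolises on exposure to Et3N, and the route is rejoined at 20.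

**Risk 3, step 10.** The bulky nitroxyl radical may couple ortho instead of para, or react sluggishly with the hindered, lipophilic naphthol. A peri O-to-O silyl shift could also expose the ring A phenol to oxidation. The fallback replaces radical oxidation by a two-electron dearomatisation and sets out from 20. PhI(OAc)2 (2.2 equiv) in MeOH at 0 °C should give the para-quinone monoketal F5 (4,4-dimethoxy). Mild aqueous acid (oxalic acid on wet SiO2) hydrolyses the ketal, and the route is rejoined at 21.

## Further compounds

F1 | step 6 | 1-(2,3-dibromo-4-methoxyphenoxy)-3-[(1S)-1-(furan-3-yl)-4-methylpent-3-enyloxy]-1,1,3,3-tetraisopropyldisiloxane | COc1ccc(O[Si](C(C)C)(C(C)C)O[Si](C(C)C)(C(C)C)O[C@@H](CC=C(C)C)c2ccoc2)c(Br)c1Br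
F2 | step 6 | disiloxane-tethered cycloadduct (ten-membered ring, bridgeheads as in 17) | COc1ccc2O[Si](C(C)C)(C(C)C)O[Si](C(C)C)(C(C)C)O[C@@H](CC=C(C)C)C3=C[C@H]4O[C@@H]3c2c14
F3 | step 9 | trans-8-(tert-butyldimethylsilyloxy)-2-[(1S)-1-(tert-butyldimethylsilyloxy)-4-methylpent-3-enyl]-5-methoxy-1,2-dihydronaphthalen-1-ol | COc1ccc(O[Si](C)(C)C(C)(C)C)c2c1C=C[C@@H]([C@@H](O[Si](C)(C)C(C)(C)C)CC=C(C)C)[C@@H]2O
F4 | step 9 | 8-(tert-butyldimethylsilyloxy)-2-[(1S)-1-(tert-butyldimethylsilyloxy)-4-methylpent-3-enyl]-5-methoxy-2H-naphthalen-1-one | COc1ccc(O[Si](C)(C)C(C)(C)C)c2c1C=C[C@@H]([C@@H](O[Si](C)(C)C(C)(C)C)CC=C(C)C)C2=O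
F5 | step 10 | 8-(tert-butyldimethylsilyloxy)-2-[(1S)-1-(tert-butyldimethylsilyloxy)-4-methylpent-3-enyl]-4,4,5-trimethoxy-4H-naphthalen-1-one | COc1ccc(O[Si](C)(C)C(C)(C)C)c2c1C(OC)(OC)C=C([C@@H](O[Si](C)(C)C(C)(C)C)CC=C(C)C)C2=O
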